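**Plan**

1. The last bond cut is the one between the bridging CH2 and C6 of ring A (the dearomatised acyl triketone); in the forward direction it is made last, by addition of ring A to an ortho-quinone methide released from a phenolic Mannich base on ring B.
2. On the chromene half, the aryl–isobutyryl bond at C8 and the aryl–CH2 bond at C6 are cut next; both arise from directed lithiations of a bis(methoxymethyl) chromene.
3. Ring C is cut at O1–C8a, C4–C4a and O1–C2 together. In rings B and C the pyran oxygen O1 and the vinylic carbon C4 sit on adjacent arene carbons (C8a, C4a), and C4a is flanked by the oxygen-bearing C5: the imprint of a 3-alkoxybenzyne that has taken up the C=O group of an enal.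
4. Ring A is cut at the C4–prenyl bond and at the ring–isobutyryl bond, back to 2-methylphloroglucinol.
5. Forward order: ring B goes from phloroglucinol to a silyl triflate, ring C closes in step 5, C6 and C8 are substituted, ring A is made separately, and the halves are joined last.
6. The single stereocentre (C4 of ring A, S) is set by the chiral ligand in a palladium-catalysed dearomative prenylation (step 11) and is not touched afterwards.

Key step: step 5

Remark: ring A is written in the enol form of the target SMILES (its keto–enol forms interconvert and C4 is S as drawn); the ligand enantiomer written in step 11 is provisional, and its mirror image would be used should the sense of induction prove opposite.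

**Route**

Step 1
Reactants: 1 phloroglucinol
Product: 2 3,5-bis(methoxymethoxy)phenol
Conditions: MOMCl (2.1 equiv), i-Pr2NEt (2.5 equiv), DMF, 0 °C → rt; chromatography
Reagents that add atoms: chloromethyl methyl ether, COCCl
Why: Williamson-type O-alkylation of three equivalent phenols is statistical, so with two equivalents of MOMCl the bis-ether should be the main fraction and can be separated from the mono- and tris-ethers.

Step 2
Reactants: 2 3,5-bis(methoxymethoxy)phenol
Product: 3 3,5-bis(methoxymethoxy)phenyl N-isopropylcarbamate
Conditions: i-PrNCO (1.2 equiv), Et3N (0.2 equiv), CH2Cl2, rt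
Reagents that add atoms: isopropyl isocyanate, CC(C)N=C=O
Why: Amine-catalysed addition of the phenol to the isocyanate (carbamoylation) installs a strong ortho-directing group that can later be removed under mild base.

Step 3
Reactants: 3 3,5-bis(methoxymethoxy)phenyl N-isopropylcarbamate
Product: 7 3,5-bis(methoxymethoxy)-2-(trimethylsilyl)phenyl N-isopropylcarbamate, via N-silyl carbamate 4 (not isolated), via aryllithium 5 (not isolated), via bis-silyl carbamate 6 (not isolated)
Conditions: TBSOTf (1.05 equiv), TMEDA (1.1 equiv), Et2O, 0 °C → rt; n-BuLi (1.2 equiv), TMEDA (1.2 equiv), −78 °C; TMSCl (3 equiv), −78 °C → rt; aq NaHSO4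
Reagents that add atoms: chlorotrimethylsilane, C[Si](C)(C)Cl
Why: Directed ortho-metalation, in which in-situ N-silylation masks the acidic N–H, the carbamate and the neighbouring MOM ether together guide n-BuLi to the ring carbon between them rather than to the carbon between the two MOM ethers, TMSCl traps the aryllithium, and the N-silyl group is lost on acidic work-up.

Step 4
Reactants: 7 3,5-bis(methoxymethoxy)-2-(trimethylsilyl)phenyl N-isopropylcarbamate
Product: 9 3,5-bis(methoxymethoxy)-2-(trimethylsilyl)phenyl trifluoromethanesulfonate, via silylphenol 8 (not isolated)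
Conditions: DBU (1.5 equiv), Et2NH (1.2 equiv), MeCN, 40 °C; then PhNTf2 (1.5 equiv), rt
Reagents that add atoms: N-phenylbis(trifluoromethanesulfonimide), O=S(=O)(N(c1ccccc1)S(=O)(=O)C(F)(F)F)C(F)(F)F
Why: The N–H carbamate is cleaved by the amidine base through E1cB elimination to the isocyanate (taken up by diethylamine), and the phenoxide is O-triflated in the same pot, under conditions that leave the aryl–silicon bond and the MOM ethers intact.

Step 5
Reactants: 9 3,5-bis(methoxymethoxy)-2-(trimethylsilyl)phenyl trifluoromethanesulfonate; 10 3-methylbut-2-enal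
Product: 14 5,7-bis(methoxymethoxy)-2,2-dimethyl-2H-chromene, via aryne 11 (not isolated), via benzoxete 12 (not isolated), via ortho-quinone methide 13 (not isolated)
Conditions: CsF (3 equiv), 10 (3 equiv), MeCN, rt → 50 °C, 9 added slowly
Reagents that add atoms: none
Why: Fluoride attack on silicon and loss of triflate release aryne 11, whose triple bond is distorted by the flanking methoxymethoxy group so that the carbon remote from it is the electrophilic terminus; the carbonyl oxygen of the enal bonds there and the aryl anion developing beside the ether closes on the carbonyl carbon, a formal [2+2] addition giving benzoxete 12. Strain-driven 4π ring opening then gives ortho-quinone methide 13. Ring C closes by a thermal, disrotatory oxa-6π electrocyclisation in which the quinone methide oxygen bonds to the dimethyl-substituted alkene terminus, driven by rearomatisation of ring B. The closest known reaction type is the fluoride-induced annulation of arynes from ortho-silylaryl triflates with α,β-unsaturated aldehydes to 2H-chromenes. No stereocentre is formed. The step needs one orientation of addition (oxygen on the aryne carbon meta to the flanking ether, carbon on the ortho one), which the inductive bias of the 3-alkoxy group secures, and it needs carbonyl addition to outrun ene reaction at the allylic methyl groups, which an excess of aldehyde and slow aryne release favour.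

Step 6
Reactants: 14 5,7-bis(methoxymethoxy)-2,2-dimethyl-2H-chromene; 15 N,N-dimethylmethyleneiminium iodide
Product: 17 1-[5,7-bis(methoxymethoxy)-2,2-dimethyl-2H-chromen-6-yl]-N,N-dimethylmethanamine, via 6-lithiochromene 16 (not isolated)
Conditions: n-BuLi (1.1 equiv), THF, 0 °C; then 15 (1.3 equiv), −78 °C → rt
Reagents that add atoms: none
Why: Directed ortho-metalation occurs at C6, the only ring carbon flanked by two chelating MOM ethers and hence the most acidic, and the aryllithium adds to the iminium carbon (Mannich-type aminomethylation), which introduces the future bridge carbon and blocks C6 at once.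

Step 7
Reactants: 17 1-[5,7-bis(methoxymethoxy)-2,2-dimethyl-2H-chromen-6-yl]-N,N-dimethylmethanamine; 18 N-methoxy-N-methylisobutyramide
Product: 21 1-{6-[(dimethylamino)methyl]-5,7-bis(methoxymethoxy)-2,2-dimethyl-2H-chromen-8-yl}-2-methylpropan-1-one, via 8-lithiochromene 19 (not isolated), via lithium hemiaminal 20 (not isolated)
Conditions: n-BuLi (1.2 equiv), TMEDA (1.2 equiv), THF, 0 °C; then 18 (1.5 equiv), −78 °C → 0 °C; aq NH4Cl
Reagents that add atoms: none
Why: With C6 occupied the only arene hydrogen left is at C8, between the C7 MOM ether and the pyran oxygen, so this second directed ortho-metalation is unambiguous, and acylation with the N-methoxy-N-methylamide stops at the ketone because the chelated tetrahedral adduct survives until work-up.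

Step 8
Reactants: 21 1-{6-[(dimethylamino)methyl]-5,7-bis(methoxymethoxy)-2,2-dimethyl-2H-chromen-8-yl}-2-methylpropan-1-one
Product: 22 1-{6-[(dimethylamino)methyl]-5,7-dihydroxy-2,2-dimethyl-2H-chromen-8-yl}-2-methylpropan-1-one
Conditions: 3 M HCl–MeOH, 40 °C; then aq NaHCO3 to pH 7–8; used at once
Reagents that add atoms: none
Why: Acid-catalysed acetal exchange with methanol removes both MOM ethers, while protonation of the amine and the deactivating C8 ketone should keep the benzylic C–N bond and the chromene double bond from ionising under these mild conditions.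

Step 9
Reactants: 23 2-methylphloroglucinol; 24 isobutyryl chloride
Product: 25 2-methyl-1-(2,4,6-trihydroxy-3-methylphenyl)propan-1-one
Conditions: AlCl3 (3.5 equiv), PhNO2, rt → 60 °C; aq HCl
Reagents that add atoms: none
Why: Friedel–Crafts acylation at one of the two equivalent free ring carbons of the electron-rich triol, which should stop after one acylation because the aluminium-chelated aryl ketone deactivates the ring.

Step 10
Reactants: 26 3-methylbut-2-en-1-ol
Product: 27 methyl 3-methylbut-2-en-1-yl carbonate
Conditions: ClCO2Me (1.2 equiv), pyridine (1.5 equiv), CH2Cl2, 0 °C → rt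
Reagents that add atoms: methyl chloroformate, COC(=O)Cl
Why: Acylation of the primary allylic alcohol by the chloroformate gives a prenyl donor that ionises readily with zerovalent palladium and supplies its own base.

Step 11
Reactants: 25 2-methyl-1-(2,4,6-trihydroxy-3-methylphenyl)propan-1-one; 27 methyl 3-methylbut-2-en-1-yl carbonate
Product: 28 (4S)-3,5-dihydroxy-4-methyl-4-(3-methylbut-2-en-1-yl)-2-(2-methylpropanoyl)cyclohexa-2,5-dien-1-one
Conditions: Pd2(dba)3·CHCl3 (2.5 mol %), (1R,2R)-N,N'-bis[2-(diphenylphosphanyl)benzoyl]cyclohexane-1,2-diamine (7.5 mol %), 25 (1.1 equiv), 27 (1.0 equiv), CH2Cl2, 0 °C → rt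
Reagents that add atoms: none
Why: Proposed new method: zerovalent palladium ionises the carbonate to a cationic π-prenyl complex of divalent palladium, CO2 and methoxide, the methoxide deprotonates 25, and the phenolate attacks the unsubstituted allyl terminus through its methyl-bearing ring carbon (the most nucleophilic carbon, as in classical geminal C-alkylation of acylphloroglucinols, with O-prenylation reversible under palladium), while the C2-symmetric ligand pocket selects one of the two enantiotopic faces of the flat arene and so sets the quaternary stereocentre; the closest known reaction types are the palladium-catalysed asymmetric allylic dearomatisation of naphthols and 3-substituted indoles (Tsuji–Trost allylic alkylation) and the racemic palladium-catalysed dearomative allylation of acylphloroglucinols.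

Step 12
Reactants: 22 1-{6-[(dimethylamino)methyl]-5,7-dihydroxy-2,2-dimethyl-2H-chromen-8-yl}-2-methylpropan-1-one; 28 (4S)-3,5-dihydroxy-4-methyl-4-(3-methylbut-2-en-1-yl)-2-(2-methylpropanoyl)cyclohexa-2,5-dien-1-one
Product: 30 (4S)-6-{[5,7-dihydroxy-2,2-dimethyl-8-(2-methylpropanoyl)-2H-chromen-6-yl]methyl}-3,5-dihydroxy-4-methyl-4-(3-methylbut-2-en-1-yl)-2-(2-methylpropanoyl)cyclohexa-2,5-dien-1-one, via ortho-quinone methide 29 (not isolated)
Conditions: 1,4-dioxane, 80 °C, argon sweep; then dilute aq HCl wash
Reagents that add atoms: none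
Why: On warming, the zwitterionic phenolic Mannich base loses dimethylamine to give ortho-quinone methide 29, which the enol of β-triketone 28 captures through its only C–H carbon (C6) in a Michael addition that rearomatises ring B; no bond to the quaternary stereocentre is involved, so its configuration is retained.

**Compound list**

1 | phloroglucinol | Oc1cc(O)cc(O)c1 | starting material
2 | 3,5-bis(methoxymethoxy)phenol | COCOc1cc(O)cc(OCOC)c1 | intermediate
3 | 3,5-bis(methoxymethoxy)phenyl N-isopropylcarbamate | COCOc1cc(OC(=O)NC(C)C)cc(OCOC)c1 | intermediate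
4 | 3,5-bis(methoxymethoxy)phenyl N-(tert-butyldimethylsilyl)-N-isopropylcarbamate | COCOc1cc(OC(=O)N(C(C)C)[Si](C)(C)C(C)(C)C)cc(OCOC)c1 | intermediate
5 | 2-lithio derivative of 4 (lithium between the carbamate oxygen and a MOM ether) | COCOc1cc(OCOC)c([Li])c(OC(=O)N(C(C)C)[Si](C)(C)C(C)(C)C)c1 | intermediate
6 | 3,5-bis(methoxymethoxy)-2-(trimethylsilyl)phenyl N-(tert-butyldimethylsilyl)-N-isopropylcarbamate | COCOc1cc(OCOC)c([Si](C)(C)C)c(OC(=O)N(C(C)C)[Si](C)(C)C(C)(C)C)c1 | intermediate
7 | 3,5-bis(methoxymethoxy)-2-(trimethylsilyl)phenyl N-isopropylcarbamate | COCOc1cc(OCOC)c([Si](C)(C)C)c(OC(=O)NC(C)C)c1 | intermediate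
8 | 3,5-bis(methoxymethoxy)-2-(trimethylsilyl)phenol (present as its amidinium phenoxide) | COCOc1cc(OCOC)c([Si](C)(C)C)c(O)c1 | intermediate
9 | 3,5-bis(methoxymethoxy)-2-(trimethylsilyl)phenyl trifluoromethanesulfonate | COCOc1cc(OCOC)c([Si](C)(C)C)c(OS(=O)(=O)C(F)(F)F)c1 | intermediate
10 | 3-methylbut-2-enal | CC(C)=CC=O | starting material
11 | 3,5-bis(methoxymethoxy)benzyne | COCOC1=CC(OCOC)=CC#C1 | intermediate
12 | 3,5-bis(methoxymethoxy)-2-(2-methylprop-1-en-1-yl)-2H-benzo[b]oxete | COCOc1cc(OCOC)c2C(C=C(C)C)Oc2c1 | intermediate
13 | 3,5-bis(methoxymethoxy)-6-(3-methylbut-2-en-1-ylidene)cyclohexa-2,4-dien-1-one | COCOC1=CC(=O)C(=CC=C(C)C)C(OCOC)=C1 | intermediate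
14 | 5,7-bis(methoxymethoxy)-2,2-dimethyl-2H-chromene | COCOc1cc(OCOC)c2C=CC(C)(C)Oc2c1 | intermediate
15 | N,N-dimethylmethyleneiminium iodide | C=[N+](C)C.[I-] | starting material
16 | 6-lithio-5,7-bis(methoxymethoxy)-2,2-dimethyl-2H-chromene | COCOc1c([Li])c(OCOC)c2C=CC(C)(C)Oc2c1 | intermediate
17 | 1-[5,7-bis(methoxymethoxy)-2,2-dimethyl-2H-chromen-6-yl]-N,N-dimethylmethanamine | COCOc1c(CN(C)C)c(OCOC)c2C=CC(C)(C)Oc2c1 | intermediate
18 | N-methoxy-N-methylisobutyramide | CC(C)C(=O)N(C)OC | starting material
19 | 8-lithio derivative of 17 | COCOc1c(CN(C)C)c(OCOC)c2C=CC(C)(C)Oc2c1[Li] | intermediate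
20 | lithium alkoxide of the tetrahedral adduct of 19 and 18 | COCOc1c(CN(C)C)c(OCOC)c2C=CC(C)(C)Oc2c1C(O[Li])(C(C)C)N(C)OC | intermediate
21 | 1-{6-[(dimethylamino)methyl]-5,7-bis(methoxymethoxy)-2,2-dimethyl-2H-chromen-8-yl}-2-methylpropan-1-one | COCOc1c(CN(C)C)c(OCOC)c2C=CC(C)(C)Oc2c1C(=O)C(C)C | intermediate
22 | 1-{6-[(dimethylamino)methyl]-5,7-dihydroxy-2,2-dimethyl-2H-chromen-8-yl}-2-methylpropan-1-one | CC(C)C(=O)c1c(O)c(CN(C)C)c(O)c2C=CC(C)(C)Oc12 | intermediate
23 | 2-methylphloroglucinol | Cc1c(O)cc(O)cc1O | starting material
24 | isobutyryl chloride | CC(C)C(=O)Cl | starting material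
25 | 2-methyl-1-(2,4,6-trihydroxy-3-methylphenyl)propan-1-one | CC(C)C(=O)c1c(O)cc(O)c(C)c1O | intermediate
26 | 3-methylbut-2-en-1-ol | CC(C)=CCO | starting material
27 | methyl 3-methylbut-2-en-1-yl carbonate | COC(=O)OCC=C(C)C | intermediate
28 | (4S)-3,5-dihydroxy-4-methyl-4-(3-methylbut-2-en-1-yl)-2-(2-methylpropanoyl)cyclohexa-2,5-dien-1-one | CC(C)=CC[C@@]1(C)C(O)=CC(=O)C(C(=O)C(C)C)=C1O | intermediate
29 | 7-hydroxy-2,2-dimethyl-6-methylidene-8-(2-methylpropanoyl)-2H-chromen-5(6H)-one | C=C1C(=O)C2=C(OC(C)(C)C=C2)C(C(=O)C(C)C)=C1O | intermediate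
30 | (4S)-6-{[5,7-dihydroxy-2,2-dimethyl-8-(2-methylpropanoyl)-2H-chromen-6-yl]methyl}-3,5-dihydroxy-4-methyl-4-(3-methylbut-2-en-1-yl)-2-(2-methylpropanoyl)cyclohexa-2,5-dien-1-one | CC(C)=CC[C@@]1(C)C(O)=C(Cc2c(O)c3c(c(C(=O)C(C)C)c2O)OC(C)(C)C=C3)C(=O)C(C(=O)C(C)C)=C1O | target

**Step count and risks**

Total step count: 12. Longest linear sequence: 9 (steps 1–8, then step 12).

Step 11 (asymmetric dearomative prenylation). The ligand may discriminate the two faces of the arene poorly, prenylation may go to the unsubstituted ring carbon with rearomatisation, or the product may be prenylated a second time at its C6. The fallback uses known chemistry and sets out from 25. Classical base-mediated dearomative C-alkylation with 1-bromo-3-methylbut-2-ene and NaOMe in MeOH at 0 °C should give racemic 3,5-dihydroxy-4-methyl-4-(3-methylbut-2-en-1-yl)-2-(2-methylpropanoyl)cyclohexa-2,5-dien-1-one F1. The enantiomers would then be separated by preparative chromatography on a chiral stationary phase (amylose tris(3,5-dimethylphenylcarbamate)), the configuration being assigned by chiroptical comparison, and the (S)-enantiomer rejoins the route at 28.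

Step 5 (aryne annulation). Hydrogen transfer from the allylic methyl groups of the enal to the aryne (ene reaction) may compete, the quinone methide may take up a second aryne, or the orientation of addition may be imperfect. The fallback sets out from 2. O-Alkylation with 3-chloro-3-methylbut-1-yne (DBU, CuCl2 catalyst, MeCN, 0 °C) should give 1,3-bis(methoxymethoxy)-5-[(2-methylbut-3-yn-2-yl)oxy]benzene F2. Heating in xylene at 140 °C should bring about aromatic propargyl Claisen rearrangement to either of the two equivalent ortho carbons, enolisation, 1,5-hydrogen shift and oxa-6π closure, returning to the route at 14.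

Step 12 (union of the halves). The bridged product may fragment reversibly (retro-Michael) and recombine to symmetrical dimers, or the quinone methide may condense with itself before the triketone intercepts it. The fallback reverses the polarity of the union and sets out from 14 and 28.
- Lithiation of 14 (n-BuLi, THF, 0 °C) and quench with TMSCl should block C6 as [5,7-bis(methoxymethoxy)-2,2-dimethyl-2H-chromen-6-yl]trimethylsilane F3.
- A second lithiation at C8 and acylation with 18 should give 1-[5,7-bis(methoxymethoxy)-2,2-dimethyl-6-(trimethylsilyl)-2H-chromen-8-yl]-2-methylpropan-1-one F4.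
- HCl–MeOH should remove both MOM ethers and, by ipso-protodesilylation, the silyl group, giving 1-(5,7-dihydroxy-2,2-dimethyl-2H-chromen-8-yl)-2-methylpropan-1-one F5.
- Separately, 28 with 15 and NaOAc in MeCN at rt should give the ring A Mannich base (4S)-6-[(dimethylamino)methyl]-3,5-dihydroxy-4-methyl-4-(3-methylbut-2-en-1-yl)-2-(2-methylpropanoyl)cyclohexa-2,5-dien-1-one F6.
- At 40 °C F6 loses dimethylamine to a 6-methylene trione, which F5 should capture through its only free arene carbon (C6), returning to the route at target 30.

Further compounds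
F1 | step 11 | racemic 3,5-dihydroxy-4-methyl-4-(3-methylbut-2-en-1-yl)-2-(2-methylpropanoyl)cyclohexa-2,5-dien-1-one | CC(C)=CCC1(C)C(O)=CC(=O)C(C(=O)C(C)C)=C1O
F2 | step 5 | 1,3-bis(methoxymethoxy)-5-[(2-methylbut-3-yn-2-yl)oxy]benzene | COCOc1cc(OCOC)cc(OC(C)(C)C#C)c1
F3 | step 12 | [5,7-bis(methoxymethoxy)-2,2-dimethyl-2H-chromen-6-yl]trimethylsilane | COCOc1c([Si](C)(C)C)c(OCOC)c2C=CC(C)(C)Oc2c1
F4 | step 12 | 1-[5,7-bis(methoxymethoxy)-2,2-dimethyl-6-(trimethylsilyl)-2H-chromen-8-yl]-2-methylpropan-1-one | COCOc1c([Si](C)(C)C)c(OCOC)c2C=CC(C)(C)Oc2c1C(=O)C(C)C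
F5 | step 12 | 1-(5,7-dihydroxy-2,2-dimethyl-2H-chromen-8-yl)-2-methylpropan-1-one | CC(C)C(=O)c1c(O)cc(O)c2C=CC(C)(C)Oc12
F6 | step 12 | (4S)-6-[(dimethylamino)methyl]-3,5-dihydroxy-4-methyl-4-(3-methylbut-2-en-1-yl)-2-(2-methylpropanoyl)cyclohexa-2,5-dien-1-one | CC(C)=CC[C@@]1(C)C(O)=C(CN(C)C)C(=O)C(C(=O)C(C)C)=C1O
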